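The trimethylcyclohexene ring (C1''–C6'') is cut at C1''–C2'' and C5''–C6''. Its C3''=C4'' alkene, flanked by the quaternary C1'' and the C2'' methine, marks it as the [4+2] adduct of a 1,2-dimethylbutadiene and a 2-methylacrolein. One catalytic enantioselective Diels–Alder reaction closes this ring, forms both bonds and sets both stereocentres. It leaves a formyl group (the future C2') as the handle for chain extension. The precursors are methacrolein and (E)-3-methylpenta-1,3-diene. The chromene C2 centre is set later by a ligand-controlled palladium O-allylation, the pyran ring is closed by metathesis, and the quinone is unveiled last.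

Key step: step 1

Numbering: chromene O1, C2–C8a; linker C1' (on C2) and C2'; cyclohexene C1'' (quaternary), C2'' (methine), C3''=C4'', C5'', C6''.

Assumption: the absolute sense of the catalyst-controlled step 1 is assigned from the accepted binding model, not from data on these substrates; if a first run shows the opposite sense, the antipodal catalyst is used and nothing else changes. In step 9, the ligand enantiomer that leads to 16 is identified by a first run.

Step 1
Reactants: 1 methacrolein; 2 (E)-3-methylpenta-1,3-diene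
Product: 3 (1R,2S)-1,2,3-trimethylcyclohex-3-ene-1-carbaldehyde (formyl cis to the C2 methyl)
Conditions: (R)-B-o-tolyl oxazaborolidine from (R)-α,α-diphenylprolinol (20 mol%), HNTf2 (16 mol%), 2 (3 equiv), CH2Cl2, −78 → −40 °C
Reagents that add atoms: none
Why: The protonated oxazaborolidine binds the formyl oxygen of s-trans methacrolein (with a formyl C–H···O contact to the ring oxygen), and the s-cis diene adds in a concerted, asynchronous [4+2] cycloaddition in which the C5''–C6'' bond from the enal β-carbon to the unsubstituted diene terminus leads. The closest known reaction type is the oxazaborolidinium-catalysed enantioselective Diels–Alder reaction of 2-substituted acroleins with acyclic dienes. The cyclohexene ring is closed by intermolecular [4+2] cycloaddition, both ring bonds (C1''–C2'' and C5''–C6'') forming in the one step. The quaternary C1'' is set by the catalyst, whose phenyl group next to the bound aldehyde screens one enal face so that the (R)-catalyst should direct the diene to the Si face of the α-carbon. C2'' is set relative to C1'' by the formyl-endo transition state with the E methyl pointing outward, which should place the formyl group cis to the C2'' methyl and the two ring methyls trans. The step needs the orientation in which the methyl-bearing diene terminus bonds to the α-carbon; the stronger directing effect of a terminal donor over an internal one, and the preference of the leading bond for the unhindered CH2 terminus, should secure it.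

Step 2
Reactants: 3 (1R,2S)-1,2,3-trimethylcyclohex-3-ene-1-carbaldehyde; 4 (triphenylphosphoranylidene)acetone
Product: 5 (3E)-4-[(1S,2S)-1,2,3-trimethylcyclohex-3-en-1-yl]but-3-en-2-one
Conditions: 4 (1.5 equiv), toluene, 110 °C
Reagents that add atoms: none
Why: Wittig olefination with a ketone-stabilised ylide should give the E enone, and the α-quaternary aldehyde can neither enolise nor epimerise.

Step 3
Reactants: 5 (3E)-4-[(1S,2S)-1,2,3-trimethylcyclohex-3-en-1-yl]but-3-en-2-one
Product: 6 4-[(1S,2R)-1,2,3-trimethylcyclohex-3-en-1-yl]butan-2-one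
Conditions: [(Ph3P)CuH]6 (0.4 equiv), H2O (5 equiv), degassed toluene, rt
Reagents that add atoms: none
Why: Conjugate reduction by the phosphine-stabilised copper hydride should deliver hydride to the enone β-carbon only, with water protonating the copper enolate and the isolated trisubstituted ring alkene and the carbonyl left untouched.

Step 4
Reactants: 6 4-[(1S,2R)-1,2,3-trimethylcyclohex-3-en-1-yl]butan-2-one; 7 triethyl phosphonoacetate
Product: 8 ethyl (2E)-3-methyl-5-[(1S,2R)-1,2,3-trimethylcyclohex-3-en-1-yl]pent-2-enoate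
Conditions: NaH, THF, 0 °C; then 6, 0 → 60 °C; chromatographic removal of the Z isomer
Reagents that add atoms: none
Why: Horner–Wadsworth–Emmons olefination of the methyl ketone should favour the E enoate (chain trans to the ester); the minor Z isomer must be removed because the alkene geometry fixes the configuration set in step 9.

Step 5
Reactants: 8 ethyl (2E)-3-methyl-5-[(1S,2R)-1,2,3-trimethylcyclohex-3-en-1-yl]pent-2-enoate
Product: 9 (2E)-3-methyl-5-[(1S,2R)-1,2,3-trimethylcyclohex-3-en-1-yl]pent-2-en-1-ol
Conditions: i-Bu2AlH (2.2 equiv), CH2Cl2, −78 °C; Rochelle salt work-up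
Reagents that add atoms: none
Why: 1,2-Reduction of the conjugated ester by the dialkylaluminium hydride should give the allylic alcohol without touching either alkene or the alkene geometry.

Step 6
Reactants: 9 (2E)-3-methyl-5-[(1S,2R)-1,2,3-trimethylcyclohex-3-en-1-yl]pent-2-en-1-ol
Product: 10 methyl (2E)-3-methyl-5-[(1S,2R)-1,2,3-trimethylcyclohex-3-en-1-yl]pent-2-en-1-yl carbonate
Conditions: ClCO2Me, pyridine, CH2Cl2, 0 °C
Reagents that add atoms: methyl chloroformate, COC(=O)Cl
Why: Acylation of the primary allylic alcohol with a chloroformate gives the ionisable carbonate whose leaving group supplies the base in step 9.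

Step 7
Reactants: 11 2,4,5-trimethoxybenzaldehyde
Product: 13 2,4,5-trimethoxyphenol, via 2,4,5-trimethoxyphenyl formate 12 (not isolated)
Conditions: mCPBA, CH2Cl2, 0 °C → rt; aq. NaHCO3 wash; then K2CO3 (0.2 equiv), MeOH, rt
Reagents that add atoms: mCPBA, OOC(=O)c1cccc(Cl)c1
Why: Baeyer–Villiger (Dakin-type) oxidation, in which the electron-rich aryl group migrates to give the aryl formate, followed by base-catalysed methanolysis of the formate to the phenol.

Step 8
Reactants: 13 2,4,5-trimethoxyphenol
Product: 15 2-hydroxy-3,5,6-trimethoxybenzaldehyde, via 2-(hydroxymethyl)-3,4,6-trimethoxyphenol 14 (not isolated)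
Conditions: MgCl2, Et3N, (CH2O)n, MeCN, reflux; 1 M HCl work-up
Reagents that add atoms: paraformaldehyde (reacts as formaldehyde), C=O
Why: Magnesium-mediated ortho-formylation of a phenol, in which the magnesium phenoxide directs formaldehyde to the only free ortho position and the benzylic alkoxide is oxidised in the flask by a second formaldehyde through an Oppenauer-type hydride transfer.

Step 9
Reactants: 10 methyl (2E)-3-methyl-5-[(1S,2R)-1,2,3-trimethylcyclohex-3-en-1-yl]pent-2-en-1-yl carbonate; 15 2-hydroxy-3,5,6-trimethoxybenzaldehyde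
Product: 16 2-{[(3S)-3-methyl-5-[(1S,2R)-1,2,3-trimethylcyclohex-3-en-1-yl]pent-1-en-3-yl]oxy}-3,5,6-trimethoxybenzaldehyde
Conditions: Pd2(dba)3·CHCl3 (2 mol%), DACH-phenyl Trost ligand (6 mol%) of the handedness that delivers (3S)-16, 15 (1.3 equiv), CH2Cl2, 0 °C → rt, stopped at full conversion of 10
Reagents that add atoms: none
Why: Palladium-catalysed asymmetric allylic etherification (Tsuji–Trost type), in which zerovalent palladium ionises the E carbonate to a π-allyl complex, the phenoxide formed by the released methoxide attacks the more substituted terminus anti to the metal to give the branched tertiary ether, and the ligand pocket selects the allyl face so that the new C–O centre should be S; kinetic control avoids re-ionisation to the linear ether.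

Step 10
Reactants: 16 2-{[(3S)-3-methyl-5-[(1S,2R)-1,2,3-trimethylcyclohex-3-en-1-yl]pent-1-en-3-yl]oxy}-3,5,6-trimethoxybenzaldehyde
Product: 17 2-ethenyl-3,4,6-trimethoxy-1-{[(3S)-3-methyl-5-[(1S,2R)-1,2,3-trimethylcyclohex-3-en-1-yl]pent-1-en-3-yl]oxy}benzene
Conditions: Ph3PCH3Br, KOt-Bu, THF, 0 °C → rt
Reagents that add atoms: methyltriphenylphosphonium bromide, C[P+](c1ccccc1)(c1ccccc1)c1ccccc1.[Br-]
Why: Wittig methylenation of the aryl aldehyde with the non-stabilised ylide; the tertiary allylic aryl ether and all stereocentres are inert to the base.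

Step 11
Reactants: 17 2-ethenyl-3,4,6-trimethoxy-1-{[(3S)-3-methyl-5-[(1S,2R)-1,2,3-trimethylcyclohex-3-en-1-yl]pent-1-en-3-yl]oxy}benzene
Product: 18 (2S)-5,6,8-trimethoxy-2-methyl-2-{2-[(1S,2R)-1,2,3-trimethylcyclohex-3-en-1-yl]ethyl}-2H-chromene
Conditions: second-generation Grubbs catalyst (H2IMes)(PCy3)Cl2Ru=CHPh (5 mol%), CH2Cl2, 40 °C
Reagents that add atoms: none
Why: Ring-closing metathesis between the styrene and the vinyl group on the quaternary carbon closes the pyran ring at C3=C4 with loss of ethylene; the trisubstituted cyclohexene is too hindered to take part and C2 is untouched.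

Step 12
Reactants: 18 (2S)-5,6,8-trimethoxy-2-methyl-2-{2-[(1S,2R)-1,2,3-trimethylcyclohex-3-en-1-yl]ethyl}-2H-chromene
Product: 19 (2S)-6-methoxy-2-methyl-2-{2-[(1S,2R)-1,2,3-trimethylcyclohex-3-en-1-yl]ethyl}-2H-chromene-5,8-dione
Conditions: (NH4)2Ce(NO3)6 (2.5 equiv), MeCN–H2O, 0 °C
Reagents that add atoms: water, O
Why: Oxidative demethylation of the para-dimethoxyarene, in which two one-electron oxidations and addition of water at the C5 and C8 methoxy-bearing carbons release methanol and give the para-quinone, with the C6 methoxy group kept.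

Compound list
1 | methacrolein (2-methylprop-2-enal) | CC(=C)C=O | starting material
2 | (E)-3-methylpenta-1,3-diene | C/C=C(C)/C=C | starting material
3 | (1R,2S)-1,2,3-trimethylcyclohex-3-ene-1-carbaldehyde | O=C[C@]1(C)CCC=C(C)[C@@H]1C | intermediate
4 | (triphenylphosphoranylidene)acetone | CC(=O)C=P(c1ccccc1)(c1ccccc1)c1ccccc1 | starting material
5 | (3E)-4-[(1S,2S)-1,2,3-trimethylcyclohex-3-en-1-yl]but-3-en-2-one | CC(=O)/C=C/[C@]1(C)CCC=C(C)[C@@H]1C | intermediate
6 | 4-[(1S,2R)-1,2,3-trimethylcyclohex-3-en-1-yl]butan-2-one | CC(=O)CC[C@]1(C)CCC=C(C)[C@@H]1C | intermediate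
7 | triethyl phosphonoacetate | CCOC(=O)CP(=O)(OCC)OCC | starting material
8 | ethyl (2E)-3-methyl-5-[(1S,2R)-1,2,3-trimethylcyclohex-3-en-1-yl]pent-2-enoate | CCOC(=O)/C=C(\C)CC[C@]1(C)CCC=C(C)[C@@H]1C | intermediate
9 | (2E)-3-methyl-5-[(1S,2R)-1,2,3-trimethylcyclohex-3-en-1-yl]pent-2-en-1-ol | OC/C=C(\C)CC[C@]1(C)CCC=C(C)[C@@H]1C | intermediate
10 | methyl (2E)-3-methyl-5-[(1S,2R)-1,2,3-trimethylcyclohex-3-en-1-yl]pent-2-en-1-yl carbonate | COC(=O)OC/C=C(\C)CC[C@]1(C)CCC=C(C)[C@@H]1C | intermediate
11 | 2,4,5-trimethoxybenzaldehyde | COc1cc(OC)c(C=O)cc1OC | starting material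
12 | 2,4,5-trimethoxyphenyl formate | COc1cc(OC)c(OC=O)cc1OC | intermediate
13 | 2,4,5-trimethoxyphenol | COc1cc(OC)c(O)cc1OC | intermediate
14 | 2-(hydroxymethyl)-3,4,6-trimethoxyphenol | COc1cc(OC)c(O)c(CO)c1OC | intermediate
15 | 2-hydroxy-3,5,6-trimethoxybenzaldehyde | COc1cc(OC)c(O)c(C=O)c1OC | intermediate
16 | 2-{[(3S)-3-methyl-5-[(1S,2R)-1,2,3-trimethylcyclohex-3-en-1-yl]pent-1-en-3-yl]oxy}-3,5,6-trimethoxybenzaldehyde | C=C[C@](C)(CC[C@]1(C)CCC=C(C)[C@@H]1C)Oc1c(C=O)c(OC)c(OC)cc1OC | intermediate
17 | 2-ethenyl-3,4,6-trimethoxy-1-{[(3S)-3-methyl-5-[(1S,2R)-1,2,3-trimethylcyclohex-3-en-1-yl]pent-1-en-3-yl]oxy}benzene | C=C[C@](C)(CC[C@]1(C)CCC=C(C)[C@@H]1C)Oc1c(C=C)c(OC)c(OC)cc1OC | intermediate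
18 | (2S)-5,6,8-trimethoxy-2-methyl-2-{2-[(1S,2R)-1,2,3-trimethylcyclohex-3-en-1-yl]ethyl}-2H-chromene | COc1cc(OC)c2c(c1OC)C=C[C@](C)(CC[C@]1(C)CCC=C(C)[C@@H]1C)O2 | intermediate
19 | (2S)-6-methoxy-2-methyl-2-{2-[(1S,2R)-1,2,3-trimethylcyclohex-3-en-1-yl]ethyl}-2H-chromene-5,8-dione | COC1=CC(=O)C2=C(C=C[C@](C)(CC[C@]3(C)CCC=C(C)[C@@H]3C)O2)C1=O | target

Total step count: 12.
Longest linear sequence: 10 steps (steps 1–6, then 9–12); the arene branch (steps 7 and 8) is 2 steps.

Steps most likely to fail

Step 1. The diene may add in the opposite orientation (unsubstituted terminus to the α-carbon), because the bond that creates the quaternary centre next to a substituted carbon is crowded. The catalyst may also discriminate the enal faces poorly with this trisubstituted diene. The fallback sets out from 2 and returns to the route at 3. Diene 2 is combined with commercial (4S)-3-acryloyl-4-benzyl-1,3-oxazolidin-2-one under Et2AlCl (CH2Cl2, −78 °C). The unbranched, chelated dienophile lowers the steric penalty on the desired orientation, and the benzyl group screens one face, so the endo adduct (4S)-4-benzyl-3-{[(1R,2R)-2,3-dimethylcyclohex-3-en-1-yl]carbonyl}-1,3-oxazolidin-2-one F1 should form. Methanolysis (MeOMgBr, MeOH, 0 °C) removes the auxiliary and gives methyl (1R,2R)-2,3-dimethylcyclohex-3-ene-1-carboxylate F2, whose C1 configuration is immaterial. Deprotonation with LDA (THF, −78 °C) and methylation with MeI, anti to the neighbouring C2 methyl, should give methyl (1R,2S)-1,2,3-trimethylcyclohex-3-ene-1-carboxylate F3. LiAlH4 (Et2O, 0 °C) gives [(1R,2S)-1,2,3-trimethylcyclohex-3-en-1-yl]methanol F4, and Swern oxidation returns aldehyde 3.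

Step 9. The hindered and fairly acidic phenoxide may attack the primary allyl terminus, the branched ether may re-ionise and drift to the linear isomer, or the ligand may discriminate the allyl faces poorly. The fallback sets out from 9 and 13 and returns to the route at 18. Alcohol 9 is oxidised with MnO2 (CH2Cl2, rt) to (2E)-3-methyl-5-[(1S,2R)-1,2,3-trimethylcyclohex-3-en-1-yl]pent-2-enal F5. F5 and phenol 13 are heated with PhB(OH)2 and catalytic propionic acid in toluene with removal of water. Ortho-alkylation followed by oxa-6π electrocyclisation should give chromene 18 together with its C2 epimer, (2R)-5,6,8-trimethoxy-2-methyl-2-{2-[(1S,2R)-1,2,3-trimethylcyclohex-3-en-1-yl]ethyl}-2H-chromene F6. The two diastereomers are separated by preparative chromatography on a chiral stationary phase. This bypasses steps 6, 8, 10 and 11, and step 12 follows from 18.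

Step 4. The olefination may give a large share of the Z enoate that is hard to remove completely, which would carry the wrong allyl geometry into step 9 and erode the C2 configuration. The fallback sets out from 6 and returns to the route at 9. Ketone 6 is deprotonated at the methyl group (LDA, THF, −78 °C) and trapped with ClP(O)(OEt)2 as diethyl 4-[(1S,2R)-1,2,3-trimethylcyclohex-3-en-1-yl]but-1-en-2-yl phosphate F7. Further LDA (−78 °C → rt) eliminates F7 to 4-[(1S,2R)-1,2,3-trimethylcyclohex-3-en-1-yl]but-1-yne F8. Zirconium-catalysed syn-carboalumination (Me3Al, Cp2ZrCl2 cat., CH2Cl2, rt) gives dimethyl[(1E)-2-methyl-4-[(1S,2R)-1,2,3-trimethylcyclohex-3-en-1-yl]but-1-en-1-yl]alumane F9. F9 is converted to the ate complex with n-BuLi and quenched with paraformaldehyde to give 9 as a single geometric isomer, bypassing 8 and step 5.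

Further compounds
F1 | step 1 | (4S)-4-benzyl-3-{[(1R,2R)-2,3-dimethylcyclohex-3-en-1-yl]carbonyl}-1,3-oxazolidin-2-one | O=C1OC[C@H](Cc2ccccc2)N1C(=O)[C@@H]3CCC=C(C)[C@@H]3C
F2 | step 1 | methyl (1R,2R)-2,3-dimethylcyclohex-3-ene-1-carboxylate | COC(=O)[C@@H]1CCC=C(C)[C@@H]1C
F3 | step 1 | methyl (1R,2S)-1,2,3-trimethylcyclohex-3-ene-1-carboxylate | COC(=O)[C@]1(C)CCC=C(C)[C@@H]1C
F4 | step 1 | [(1R,2S)-1,2,3-trimethylcyclohex-3-en-1-yl]methanol | OC[C@]1(C)CCC=C(C)[C@@H]1C
F5 | step 9 | (2E)-3-methyl-5-[(1S,2R)-1,2,3-trimethylcyclohex-3-en-1-yl]pent-2-enal | O=C/C=C(\C)CC[C@]1(C)CCC=C(C)[C@@H]1C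
F6 | step 9 | (2R)-5,6,8-trimethoxy-2-methyl-2-{2-[(1S,2R)-1,2,3-trimethylcyclohex-3-en-1-yl]ethyl}-2H-chromene | COc1cc(OC)c2c(c1OC)C=C[C@@](C)(CC[C@]1(C)CCC=C(C)[C@@H]1C)O2
F7 | step 4 | diethyl 4-[(1S,2R)-1,2,3-trimethylcyclohex-3-en-1-yl]but-1-en-2-yl phosphate | C=C(CC[C@]1(C)CCC=C(C)[C@@H]1C)OP(=O)(OCC)OCC
F8 | step 4 | 4-[(1S,2R)-1,2,3-trimethylcyclohex-3-en-1-yl]but-1-yne | C#CCC[C@]1(C)CCC=C(C)[C@@H]1C
F9 | step 4 | dimethyl[(1E)-2-methyl-4-[(1S,2R)-1,2,3-trimethylcyclohex-3-en-1-yl]but-1-en-1-yl]alumane | C[Al](C)/C=C(\C)CC[C@]1(C)CCC=C(C)[C@@H]1C
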